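## The problem

Compound 24 is a 2,3-trans 2,3-diaryl-5,7-dihydroxychroman-4-one. Ring A (the phloroglucinol ring) is fused through C4a–C8a to the pyranone ring C; C2 carries the 4-hydroxyphenyl ring B; C3 carries ring D, a 2-hydroxyphenyl group whose C5 bears an E-enone ending in the 2,4-dihydroxyphenyl ketone ring E. The only stereocentres are C2 (S) and C3 (R). C3 is benzylic and α to the C4 ketone, so it equilibrates to the trans, diequatorial isomer and can follow C2; only C2 has to be set absolutely. The same acidity is the main hazard: a base that enolises C3 can expel O1 (E1cB), opening ring C to an achiral α-aryl chalcone and erasing both centres. Ionisation of the O1–C2 bond, assisted by the para-oxygenated ring B, followed by re-equilibration of C3 has the same effect. The enone excludes hydrogenolysis, the 2'-hydroxy enone can close to a second chromanone under base, and six phenols must be carried or revealed without strong base or hot protic acid. The structure opens at ring C: with ring A pared down to its fusion bond C4a=C8a, ring C is a 2,3-diaryl-2,3-dihydropyran-4-one, O1–C2(aryl)–C3(aryl)–C4(=O)–C4a=C8a. That is the retron of an aryl aldehyde (C2, O1) and a 4-aryl-1-methoxy-3-silyloxy diene (C3, C4, C4a, C8a). The price is that ring A must afterwards be grown on the C4a=C8a enone without base.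

## Retrosynthesis

**24 ⇒ 23.** The four O–CH2Ph bonds of 23 are cut last. Benzyl ethers survive every reagent of the route (Grignard reagents, silyl triflates, a zirconium Lewis acid, peracid, 80 °C) and can be removed without hydrogen or base, by BCl3 with pentamethylbenzene as cation trap. The two ring A phenols are never protected, because protecting them would require base on the finished chromanone.

**23 ⇒ 17 + 22.** The bond between C5 of ring D and the enone β-carbon is cut. A hydroxide-mediated aldol condensation would open ring C. A Heck reaction with an aryl vinyl ketone needs hot amine or acetate, and the free ring A phenols would add to the vinyl ketone. A Stille coupling of aryl bromide 17 with the E β-stannyl enone 22 needs no base and tolerates free phenols. Bromide 17 is the complete stereodefined core. Stannane 22 comes in two steps from aldehyde 18 and bis-stannane 19, through vinyllithium 20 and alcohol 21.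

**17 ⇒ 12 + 14.** Ring A is cut at C4a–C5 and C8–C8a. The four carbons C5–C8 with oxygen on C5 and C7 are the bis-silyl dienol ether 14 of methyl acetoacetate 13. Its nucleophilic CH2 terminus must go to C8a, the enone β-carbon, which places the ketene acetal carbon on C4a, next to the C4 ketone. For an arene to result, C4a must carry a leaving group. In cycloadduct 15 that group sits on a quaternary carbon and the only neighbouring hydrogen, H8a, is cis to it, so only a thermal syn elimination can work; this points to a sulfoxide, which also activates the dienophile. Loss of benzenesulfenic acid gives 16, and acid removes methanol and silicon to give the phenol tautomer 17. Sulfoxide 12 comes from pyranone 10 by α-sulfenylation to 11 and oxidation. This annulation is the least precedented part of the plan; it is accepted because it needs no base.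

**10 ⇒ 7 + 8 (key disconnection).** C2–C3 and O1–C8a are cut. Aldehyde 8 supplies C2, O1 and ring B; diene 7 supplies C3 with ring D, the C4 carbonyl and the C4a=C8a enol ether. A chiral zirconium binaphtholate joins them through the anti aldol 9, and acid closes ring C. Compared with the later annulation this cut has close precedent, sets both stereocentres in the ring-forming step and delivers the carbonyl at C4 in the right oxidation state. The forward reaction has to control the aldehyde face; the trans relationship is secured twice, kinetically and by equilibration at C3.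

**7 ⇒ 6 ⇒ 5 ⇒ 4 ⇒ 3 ⇒ 2 ⇒ 1.** Diene 7 is the silyl enol ether of β-methoxy enone 6, which is the methanol adduct of ynone 5. Ynone 5 comes from ethynylmagnesium bromide and N-methoxy-N-methylamide 4. The amide derives from benzyl ester 3, made by double benzylation of bromo acid 2, the para-bromination product of 2-hydroxyphenylacetic acid 1. The bromine is an inert spectator until the Stille step.

## Roads not taken

**Alternative 1:** ortho-quinone methide plus stilbene. The cut is at O1–C2 and C3–C4. A chiral phosphoric acid dehydrates 3,5-bis(benzyloxy)-2-(hydroxymethyl)phenol A2 to its ortho-quinone methide, which adds across the E-stilbene A3 to give the 2,3-trans chroman A1.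
- Merits: both stereocentres arise in one organocatalytic step from two flat precursors, the trans relationship follows from the alkene geometry, and ring A arrives intact. In that respect it is better than the chosen plan, which must build ring A by an unproven annulation.
- Weak points: A1 has a methylene at C4. The ketone must be introduced by benzylic oxidation next to C2–H, which is itself benzylic, α to oxygen and activated by ring B; dehydrogenation toward a chromene or flavylium and attack at C2 are the likely outcomes. The free phenol of A3, needed for reactivity, adds a protecting-group change.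
- Comparison: the chosen plan carries the C4 carbonyl from the diene and never oxidises the stereodefined core. Against Alternative 1 it has to set a longer sequence and the risk of step 11.

**Alternative 2:** rhodium carbene C–H insertion. The cut is at C2–C3. Rh2(PTTL)4, dirhodium tetrakis[N-phthaloyl-tert-leucinate] (whichever enantiomer gives the 2S product), turns diazoketone A4 into a carbene at C3 that inserts into an O–CH2–aryl C–H bond to give chromanone A5.
- Merits: ring A comes from phloroglucinol, the carbonyl is in place, and only coupling and deprotection remain after the key step. It is clearly shorter than the chosen plan.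
- Weak points: ring closure is an insertion that forms a six-membered ring, less favoured than the usual five-membered mode. It competes with attack on the electron-rich arenes and on the other benzylic ethers. Three identical 4-benzyloxybenzyl groups are needed only to make the two ortho ethers equivalent. Enantiocontrol for this ring size rests on little precedent.
- Comparison: both plans rely on equilibration of C3. The chosen plan sets against the shorter route a C–C bond formation (aldehyde plus 4-substituted silyloxy diene) whose selectivity model is established.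

**Alternative 3:** aryne annulation of an anti aldol ester. The cut is at O1–C8a and C4–C4a. CsF releases the alkoxide of A6 and the aryne of A7; the alkoxide adds to the aryne and the aryl anion closes on the methyl ester to give A8.
- Merits: convergent, ring A is a ready-made arene, and the 3-alkoxy group of the aryne directs the regiochemistry. Its step economy after ring formation is as good as that of Alternative 2 and better than the chosen plan.
- Weak points: the stereocentres must come from a separate asymmetric anti aldol of an arylacetate. Fluoride then generates a β-alkoxide of that aldol (retro-aldol, epimerisation), and the product A8 sits in basic fluoride, the conditions that open ring C. A7 needs several steps.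
- Comparison: the chosen plan forms both centres in the catalytic ring-forming step and exposes the β-oxy ketone to nothing more basic than pyridine. It pays with the ring A annulation.

Key step: step 7

Assumption: the sense of induction is not known for this diene; the catalyst from (S)-3,3'-diiodo-1,1'-bi-2-naphthol is written on the assumption that it directs attack to the Si face of 8 (giving 2S), and the (R)-ligand would be used if the first run showed the opposite.

## Route

Step 1
Reactants: 1 2-hydroxyphenylacetic acid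
Product: 2 2-(5-bromo-2-hydroxyphenyl)acetic acid
Conditions: NBS, MeCN, 0 °C → rt
Reagents that add atoms: N-bromosuccinimide, O=C1CCC(=O)N1Br
Why: Electrophilic aromatic bromination; the phenol directs to its para position (C5), the ortho position being the minor site.

Step 2
Reactants: 2 2-(5-bromo-2-hydroxyphenyl)acetic acid
Product: 3 benzyl 2-[2-(benzyloxy)-5-bromophenyl]acetate
Conditions: BnBr, K2CO3, DMF, rt → 50 °C
Reagents that add atoms: benzyl bromide, BrCc1ccccc1
Why: Williamson etherification and carboxylate alkylation (SN2) benzylate both acidic sites in one operation; carbonate is too weak to alkylate the benzylic CH2.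

Step 3
Reactants: 3 benzyl 2-[2-(benzyloxy)-5-bromophenyl]acetate
Product: 4 2-[2-(benzyloxy)-5-bromophenyl]-N-methoxy-N-methylacetamide
Conditions: MeNH(OMe)·HCl, i-PrMgCl, THF, −20 → 0 °C
Reagents that add atoms: N,O-dimethylhydroxylamine hydrochloride, CNOC.Cl
Why: Ester aminolysis by the chloromagnesium amide of N,O-dimethylhydroxylamine; the unactivated aryl bromide does not exchange with i-PrMgCl at this temperature.

Step 4
Reactants: 4 2-[2-(benzyloxy)-5-bromophenyl]-N-methoxy-N-methylacetamide
Product: 5 1-[2-(benzyloxy)-5-bromophenyl]but-3-yn-2-one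
Conditions: HC≡CMgBr, THF, 0 °C; aq. NaHSO4
Reagents that add atoms: ethynylmagnesium bromide, C#C[Mg]Br
Why: Weinreb ketone synthesis; the chelated tetrahedral intermediate prevents over-addition, and the acidic quench keeps the released amine from adding to the ynone.

Step 5
Reactants: 5 1-[2-(benzyloxy)-5-bromophenyl]but-3-yn-2-one
Product: 6 (3E)-1-[2-(benzyloxy)-5-bromophenyl]-4-methoxybut-3-en-2-one
Conditions: MeOH, DABCO (10 mol%), CH2Cl2, 0 °C → rt
Reagents that add atoms: methanol, CO
Why: Amine-catalysed conjugate addition of methanol to a terminal ynone (oxa-Michael); reversible addition of the amine equilibrates the product to the E β-methoxy enone.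

Step 6
Reactants: 6 (3E)-1-[2-(benzyloxy)-5-bromophenyl]-4-methoxybut-3-en-2-one
Product: 7 (1E,3Z)-4-[2-(benzyloxy)-5-bromophenyl]-1-methoxy-3-(trimethylsilyloxy)buta-1,3-diene
Conditions: TMSOTf, Et3N, Et2O, 0 °C
Reagents that add atoms: trimethylsilyl trifluoromethanesulfonate, C[Si](C)(C)OS(=O)(=O)C(F)(F)F
Why: Soft enolisation and O-silylation at the only enolisable, benzylic position; the Z enol ether (aryl cis to OSi) avoids allylic strain with the methoxyvinyl group. The diene is used crude after removal of the ammonium salt.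

Step 7
Reactants: 7 (1E,3Z)-4-[2-(benzyloxy)-5-bromophenyl]-1-methoxy-3-(trimethylsilyloxy)buta-1,3-diene; 8 4-(benzyloxy)benzaldehyde
Product: 10 (2S,3R)-3-[2-(benzyloxy)-5-bromophenyl]-2-[4-(benzyloxy)phenyl]-2,3-dihydro-4H-pyran-4-one, via anti-aldol silyl ether 9 (not isolated)
Conditions: Zr(OtBu)4 (10 mol%), (S)-3,3'-diiodo-1,1'-bi-2-naphthol (12 mol%), n-PrOH, H2O (cat.), toluene, −20 °C; then TFA, CH2Cl2, 0 °C
Reagents that add atoms: none
Why: The zirconium binaphtholate, a chiral Lewis acid, binds aldehyde 8, and the aryl-bearing terminus of diene 7 attacks the carbonyl carbon in an open Mukaiyama aldol transition state, forming C2–C3 and giving silyl ether 9. TFA then lets the C2 oxygen add to the methoxy-bearing enone carbon and expel methanol (6-endo-trig oxa-Michael addition, then β-elimination), forming O1–C6 (the future C8a) and closing ring C; overall a stepwise formal hetero-[4+2]. The closest known reaction type is the zirconium–binaphthol-catalysed hetero-Diels–Alder reaction of aldehydes with 4-substituted 1-alkoxy-3-silyloxy dienes, which is 2,3-trans selective. C2 is controlled by the catalyst: the 3,3'-diiodobinaphtholate ligands shield one face of the bound aldehyde so that the Si face is attacked (2S). C3 is controlled relative to C2 by the open transition state, which gives the anti aldol and hence the trans pyranone whatever the enol ether geometry. Because C3 is benzylic and α to the ketone, any cis isomer should equilibrate to the diequatorial trans isomer in the acid of the ring closure. The step needs enantioface selectivity at the aldehyde and reaction at the diene terminus remote from the methoxy group; the silyl enol ether makes that terminus the nucleophile, and the aryl bromide and benzyl ethers are inert to the Lewis acid.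

Step 8
Reactants: 10 (2S,3R)-3-[2-(benzyloxy)-5-bromophenyl]-2-[4-(benzyloxy)phenyl]-2,3-dihydro-4H-pyran-4-one
Product: 11 (2S,3R)-3-[2-(benzyloxy)-5-bromophenyl]-2-[4-(benzyloxy)phenyl]-5-(phenylsulfanyl)-2,3-dihydro-4H-pyran-4-one
Conditions: PhSCl, CH2Cl2, −78 °C; then pyridine, −78 → 0 °C
Reagents that add atoms: benzenesulfenyl chloride, ClSc1ccccc1
Why: Electrophilic α-sulfenylation of a vinylogous ester: the enol ether double bond attacks sulfur at C5 (the future C4a) and pyridine removes HCl from the adduct, the same addition–elimination as α-iodination or α-selenenylation of enones. Pyridine at low temperature does not enolise C3.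

Step 9
Reactants: 11 (2S,3R)-3-[2-(benzyloxy)-5-bromophenyl]-2-[4-(benzyloxy)phenyl]-5-(phenylsulfanyl)-2,3-dihydro-4H-pyran-4-one
Product: 12 (2S,3R)-3-[2-(benzyloxy)-5-bromophenyl]-2-[4-(benzyloxy)phenyl]-5-(phenylsulfinyl)-2,3-dihydro-4H-pyran-4-one (both sulfur epimers)
Conditions: mCPBA (1.0 equiv), CH2Cl2, −78 → −40 °C
Reagents that add atoms: 3-chloroperoxybenzoic acid, OOC(=O)c1cccc(Cl)c1
Why: Sulfide-to-sulfoxide oxidation with one equivalent of peracid, far faster than attack on the electron-poor enone; both sulfur epimers are used because sulfur is lost in step 11.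

Step 10
Reactants: 13 methyl acetoacetate
Product: 14 1-methoxy-1,3-bis(trimethylsilyloxy)buta-1,3-diene (ketene acetal geometry immaterial)
Conditions: TMSOTf (2.1 equiv), Et3N, Et2O, 0 °C → rt
Reagents that add atoms: trimethylsilyl trifluoromethanesulfonate, C[Si](C)(C)OS(=O)(=O)C(F)(F)F
Why: Double soft enolisation and O-silylation of a β-keto ester gives the 1,3-bis(silyloxy)diene, used freshly prepared.

Step 11
Reactants: 12 (2S,3R)-3-[2-(benzyloxy)-5-bromophenyl]-2-[4-(benzyloxy)phenyl]-5-(phenylsulfinyl)-2,3-dihydro-4H-pyran-4-one; 14 1-methoxy-1,3-bis(trimethylsilyloxy)buta-1,3-diene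
Product: 17 (2S,3R)-3-[2-(benzyloxy)-5-bromophenyl]-2-[4-(benzyloxy)phenyl]-5,7-dihydroxychroman-4-one, via sulfinyl cycloadduct 15 (not isolated), via bis-silyl dienyl ketal 16 (not isolated)
Conditions: toluene, 80 °C; then 1 M HCl, THF, 0 °C → rt
Reagents that add atoms: none
Why: Proposed new method: the α-sulfinyl β-alkoxy enone of 12 is a doubly activated dienophile whose β-carbon (future C8a) takes the nucleophilic CH2 terminus of 14 while the ketene acetal carbon bonds to C4a in a polarised, possibly stepwise [4+2] cycloaddition to 15. The sulfinyl group and H8a are cis and leave by thermal syn elimination to 16, and acid removes methanol and both silyl groups so that the ring tautomerises to the 5,7-dihydroxyarene. No base is present and C2 and C3 are untouched. The closest known reaction types are the Diels–Alder reactions of 3-substituted chromones with 1-methoxy-3-silyloxy dienes to give xanthones and of sulfinyl or halo quinones with 1,1-dioxygenated 3-silyloxy dienes to give resorcinol rings.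

Step 12
Reactants: 18 2,4-bis(benzyloxy)benzaldehyde; 19 (E)-1,2-bis(tributylstannyl)ethene
Product: 21 (2E)-1-[2,4-bis(benzyloxy)phenyl]-3-(tributylstannyl)prop-2-en-1-ol (racemic), via (E)-2-(tributylstannyl)vinyllithium 20 (not isolated)
Conditions: n-BuLi, THF, −78 °C; then 18, −78 °C; aq. NH4Cl
Reagents that add atoms: none
Why: Tin–lithium exchange on one terminus of 19 gives vinyllithium 20, which adds 1,2 to the aldehyde with retention of the E geometry.

Step 13
Reactants: 21 (2E)-1-[2,4-bis(benzyloxy)phenyl]-3-(tributylstannyl)prop-2-en-1-ol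
Product: 22 (2E)-1-[2,4-bis(benzyloxy)phenyl]-3-(tributylstannyl)prop-2-en-1-one
Conditions: MnO2, CH2Cl2, rt
Reagents that add atoms: none
Why: MnO2 oxidation of an alcohol that is both allylic and benzylic; the vinylstannane and benzyl ethers are inert.

Step 14
Reactants: 17 (2S,3R)-3-[2-(benzyloxy)-5-bromophenyl]-2-[4-(benzyloxy)phenyl]-5,7-dihydroxychroman-4-one; 22 (2E)-1-[2,4-bis(benzyloxy)phenyl]-3-(tributylstannyl)prop-2-en-1-one
Product: 23 (2S,3R)-3-{2-(benzyloxy)-5-[(1E)-3-[2,4-bis(benzyloxy)phenyl]-3-oxoprop-1-en-1-yl]phenyl}-2-[4-(benzyloxy)phenyl]-5,7-dihydroxychroman-4-one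
Conditions: Pd(PPh3)4 (5 mol%), CuI (10 mol%), DMF, 70 °C
Reagents that add atoms: none
Why: Stille coupling: oxidative addition of zerovalent palladium into the aryl bromide, copper-assisted transmetalation of the β-stannyl enone with retention of E geometry, reductive elimination. No base is present, so the C3 enolate that would open ring C cannot form, and the free ring A phenols are tolerated.

Step 15
Reactants: 23 (2S,3R)-3-{2-(benzyloxy)-5-[(1E)-3-[2,4-bis(benzyloxy)phenyl]-3-oxoprop-1-en-1-yl]phenyl}-2-[4-(benzyloxy)phenyl]-5,7-dihydroxychroman-4-one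
Product: 24 (2S,3R)-3-{5-[(1E)-3-(2,4-dihydroxyphenyl)-3-oxoprop-1-en-1-yl]-2-hydroxyphenyl}-5,7-dihydroxy-2-(4-hydroxyphenyl)chroman-4-one
Conditions: BCl3, C6HMe5, CH2Cl2, −78 → −40 °C; MeOH quench
Reagents that add atoms: none
Why: Lewis acid cleavage of aryl benzyl ethers, with pentamethylbenzene trapping the benzyl cations by Friedel–Crafts alkylation so that rings A and E are not benzylated. No hydrogen is used, so the enone survives, and the low temperature and absence of base protect C2 and C3.

## Compound list

1 | 2-hydroxyphenylacetic acid | OC(=O)Cc1ccccc1O | starting material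
2 | 2-(5-bromo-2-hydroxyphenyl)acetic acid | OC(=O)Cc1cc(Br)ccc1O | intermediate
3 | benzyl 2-[2-(benzyloxy)-5-bromophenyl]acetate | O=C(Cc1cc(Br)ccc1OCc1ccccc1)OCc1ccccc1 | intermediate
4 | 2-[2-(benzyloxy)-5-bromophenyl]-N-methoxy-N-methylacetamide | CON(C)C(=O)Cc1cc(Br)ccc1OCc1ccccc1 | intermediate
5 | 1-[2-(benzyloxy)-5-bromophenyl]but-3-yn-2-one | C#CC(=O)Cc1cc(Br)ccc1OCc1ccccc1 | intermediate
6 | (3E)-1-[2-(benzyloxy)-5-bromophenyl]-4-methoxybut-3-en-2-one | CO/C=C/C(=O)Cc1cc(Br)ccc1OCc1ccccc1 | intermediate
7 | (1E,3Z)-4-[2-(benzyloxy)-5-bromophenyl]-1-methoxy-3-(trimethylsilyloxy)buta-1,3-diene | CO/C=C/C(O[Si](C)(C)C)=C/c1cc(Br)ccc1OCc1ccccc1 | intermediate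
8 | 4-(benzyloxy)benzaldehyde | O=Cc1ccc(OCc2ccccc2)cc1 | starting material
9 | (1E,4R,5S)-4-[2-(benzyloxy)-5-bromophenyl]-5-[4-(benzyloxy)phenyl]-1-methoxy-5-(trimethylsilyloxy)pent-1-en-3-one | Brc1ccc(OCc2ccccc2)c([C@H]([C@H](O[Si](C)(C)C)c2ccc(OCc3ccccc3)cc2)C(=O)/C=C/OC)c1 | intermediate (not isolated)
10 | (2S,3R)-3-[2-(benzyloxy)-5-bromophenyl]-2-[4-(benzyloxy)phenyl]-2,3-dihydro-4H-pyran-4-one | Brc1ccc(OCc2ccccc2)c([C@H]2C(=O)C=CO[C@@H]2c2ccc(OCc3ccccc3)cc2)c1 | intermediate
11 | (2S,3R)-3-[2-(benzyloxy)-5-bromophenyl]-2-[4-(benzyloxy)phenyl]-5-(phenylsulfanyl)-2,3-dihydro-4H-pyran-4-one | Brc1ccc(OCc2ccccc2)c([C@H]2C(=O)C(Sc3ccccc3)=CO[C@@H]2c2ccc(OCc3ccccc3)cc2)c1 | intermediate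
12 | (2S,3R)-3-[2-(benzyloxy)-5-bromophenyl]-2-[4-(benzyloxy)phenyl]-5-(phenylsulfinyl)-2,3-dihydro-4H-pyran-4-one, both sulfur epimers | Brc1ccc(OCc2ccccc2)c([C@H]2C(=O)C(S(=O)c3ccccc3)=CO[C@@H]2c2ccc(OCc3ccccc3)cc2)c1 | intermediate
13 | methyl acetoacetate | COC(=O)CC(C)=O | starting material
14 | 1-methoxy-1,3-bis(trimethylsilyloxy)buta-1,3-diene | COC(O[Si](C)(C)C)=CC(=C)O[Si](C)(C)C | intermediate
15 | (2S,3R)-3-[2-(benzyloxy)-5-bromophenyl]-2-[4-(benzyloxy)phenyl]-5-methoxy-4a-(phenylsulfinyl)-5,7-bis(trimethylsilyloxy)-2,3,4a,5,8,8a-hexahydro-4H-chromen-4-one, cis ring fusion, C5 and sulfur undefined | Brc1ccc(OCc2ccccc2)c([C@H]2C(=O)C3(S(=O)c4ccccc4)C(OC)(O[Si](C)(C)C)C=C(O[Si](C)(C)C)CC3O[C@@H]2c2ccc(OCc3ccccc3)cc2)c1 | intermediate (not isolated)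
16 | (2S,3R)-3-[2-(benzyloxy)-5-bromophenyl]-2-[4-(benzyloxy)phenyl]-5-methoxy-5,7-bis(trimethylsilyloxy)-2,3,5,8-tetrahydro-4H-chromen-4-one, C5 undefined | Brc1ccc(OCc2ccccc2)c([C@H]2C(=O)C3=C(CC(O[Si](C)(C)C)=CC3(OC)O[Si](C)(C)C)O[C@@H]2c2ccc(OCc3ccccc3)cc2)c1 | intermediate (not isolated)
17 | (2S,3R)-3-[2-(benzyloxy)-5-bromophenyl]-2-[4-(benzyloxy)phenyl]-5,7-dihydroxychroman-4-one | Brc1ccc(OCc2ccccc2)c([C@H]2C(=O)c3c(O)cc(O)cc3O[C@@H]2c2ccc(OCc3ccccc3)cc2)c1 | intermediate
18 | 2,4-bis(benzyloxy)benzaldehyde | O=Cc1ccc(OCc2ccccc2)cc1OCc1ccccc1 | starting material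
19 | (E)-1,2-bis(tributylstannyl)ethene | CCCC[Sn](CCCC)(CCCC)/C=C/[Sn](CCCC)(CCCC)CCCC | starting material
20 | (E)-2-(tributylstannyl)vinyllithium | [Li]/C=C/[Sn](CCCC)(CCCC)CCCC | intermediate (not isolated)
21 | (2E)-1-[2,4-bis(benzyloxy)phenyl]-3-(tributylstannyl)prop-2-en-1-ol, racemic | OC(/C=C/[Sn](CCCC)(CCCC)CCCC)c1ccc(OCc2ccccc2)cc1OCc1ccccc1 | intermediate
22 | (2E)-1-[2,4-bis(benzyloxy)phenyl]-3-(tributylstannyl)prop-2-en-1-one | O=C(/C=C/[Sn](CCCC)(CCCC)CCCC)c1ccc(OCc2ccccc2)cc1OCc1ccccc1 | intermediate
23 | (2S,3R)-3-{2-(benzyloxy)-5-[(1E)-3-[2,4-bis(benzyloxy)phenyl]-3-oxoprop-1-en-1-yl]phenyl}-2-[4-(benzyloxy)phenyl]-5,7-dihydroxychroman-4-one | O=C(/C=C/c1ccc(OCc2ccccc2)c([C@H]2C(=O)c3c(O)cc(O)cc3O[C@@H]2c2ccc(OCc3ccccc3)cc2)c1)c1ccc(OCc2ccccc2)cc1OCc1ccccc1 | intermediate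
24 | (2S,3R)-3-{5-[(1E)-3-(2,4-dihydroxyphenyl)-3-oxoprop-1-en-1-yl]-2-hydroxyphenyl}-5,7-dihydroxy-2-(4-hydroxyphenyl)chroman-4-one | O=C(/C=C/c1ccc(O)c([C@H]2C(=O)c3c(O)cc(O)cc3O[C@@H]2c2ccc(O)cc2)c1)c1ccc(O)cc1O | target

## Step count and uncertain steps

Total: 15 steps. Longest linear sequence: 12 steps (steps 1–9, 11, 14, 15); side branches are step 10 and steps 12–13.

**Step 11 (Proposed new method).** The likeliest failure is that the diene adds only at C8a (Michael-type) without closing on the fully substituted C4a, or is consumed by silyl transfer and by the sulfenic acid, so that no arene forms. The fallback uses known chemistry, gives up catalytic control of the core and relies on separation. It sets out from ester 3 and aldehyde 8 and returns at 17. Saponification of 3 (LiOH, aq. THF) gives 2-[2-(benzyloxy)-5-bromophenyl]acetic acid F1. Friedel–Crafts acylation of phloroglucinol with F1 (BF3·OEt2, 70 °C) gives the deoxybenzoin 2-[2-(benzyloxy)-5-bromophenyl]-1-(2,4,6-trihydroxyphenyl)ethan-1-one F2. Condensation of F2 with 8 (piperidine, EtOH, reflux) passes through the α-aryl chalcone and closes under thermodynamic control to the racemic trans chromanone, that is 17 together with its enantiomer (2R,3S)-3-[2-(benzyloxy)-5-bromophenyl]-2-[4-(benzyloxy)phenyl]-5,7-dihydroxychroman-4-one F3, from which 17 is separated on a chiral stationary phase.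

**Step 7 (key step).** The electron-rich aldehyde 8 is a weak electrophile and the 4-aryl diene a hindered nucleophile, so an uncatalysed or silyl-cation-mediated background addition may outrun the catalysed pathway and erode facial selectivity; residual amine from step 6 may also displace the ligand. The fallback replaces catalyst control by a stoichiometric chiral boron enolate; it sets out from enone 6 and returns at 10. Enolisation of 6 with the appropriate enantiomer of diisopinocampheylboron triflate, (Ipc)2BOTf, and i-Pr2NEt (CH2Cl2, −78 °C), then addition of 8, should give through a closed chair transition state the syn aldol (1E,4S,5S)-4-[2-(benzyloxy)-5-bromophenyl]-5-[4-(benzyloxy)phenyl]-5-hydroxy-1-methoxypent-1-en-3-one F4, with the boron ligands fixing the carbinol centre. TFA (CH2Cl2, 0 °C) closes F4 with loss of methanol to the cis pyranone (2S,3S)-3-[2-(benzyloxy)-5-bromophenyl]-2-[4-(benzyloxy)phenyl]-2,3-dihydro-4H-pyran-4-one F5, which equilibrates at C3 in the same acid to 10.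

**Step 8.** Addition of the sulfenyl chloride across the enol ether without clean loss of HCl, or competing sulfenylation of the benzyloxyarene rings, would give mixtures. The fallback sets out from 10 and returns at 11. I2 and pyridine (CH2Cl2, rt) give (2S,3R)-3-[2-(benzyloxy)-5-bromophenyl]-2-[4-(benzyloxy)phenyl]-5-iodo-2,3-dihydro-4H-pyran-4-one F6 by the standard α-iodination of enones. CuSPh (DMF, 70 °C) then replaces the vinylic iodide, without added base and without touching the aryl bromide, to give 11.

**Step 14.** Transmetalation of the electron-poor β-stannyl enone onto an electron-rich arylpalladium bromide may be slow, leading to protodestannylation and homocoupling of 22. The fallback sets out from 17 and 18 and returns at 23. Stille coupling of 17 with tributyl(vinyl)stannane (Pd(PPh3)4, toluene, 100 °C) gives the styrene (2S,3R)-3-[2-(benzyloxy)-5-ethenylphenyl]-2-[4-(benzyloxy)phenyl]-5,7-dihydroxychroman-4-one F7. Vinylmagnesium bromide adds to 18 to give 1-[2,4-bis(benzyloxy)phenyl]prop-2-en-1-ol F8, and MnO2 oxidises it to 1-[2,4-bis(benzyloxy)phenyl]prop-2-en-1-one F9. Cross-metathesis of F7 with F9 (second-generation Hoveyda–Grubbs catalyst, CH2Cl2, 40 °C), neutral and E-selective, gives 23.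

**Step 15.** While the slow, non-chelated ethers are being cleaved, liberated benzyl cations may alkylate rings A and E, HCl may add across the enone, and prolonged Lewis acid contact may ionise the O1–C2 bond. The fallback moves the BCl3 step ahead of the coupling and carries ring E with acid-labile groups; it sets out from 17 and returns at 24. BCl3 and C6HMe5 (CH2Cl2, −78 °C) cleave the two benzyl ethers of 17 to (2S,3R)-3-(5-bromo-2-hydroxyphenyl)-5,7-dihydroxy-2-(4-hydroxyphenyl)chroman-4-one F10. Separately, 2,4-dihydroxybenzaldehyde and MOMCl/i-Pr2NEt give 2,4-bis(methoxymethoxy)benzaldehyde F11, which is taken as in steps 12 and 13 to (2E)-1-[2,4-bis(methoxymethoxy)phenyl]-3-(tributylstannyl)prop-2-en-1-ol F12 and (2E)-1-[2,4-bis(methoxymethoxy)phenyl]-3-(tributylstannyl)prop-2-en-1-one F13. Stille coupling of F10 with F13 under the conditions of step 14 gives (2S,3R)-3-{5-[(1E)-3-[2,4-bis(methoxymethoxy)phenyl]-3-oxoprop-1-en-1-yl]-2-hydroxyphenyl}-5,7-dihydroxy-2-(4-hydroxyphenyl)chroman-4-one F14, and HCl in MeOH at 40 °C releases 24.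

## Further compounds

F1 | step 11 | 2-[2-(benzyloxy)-5-bromophenyl]acetic acid | OC(=O)Cc1cc(Br)ccc1OCc1ccccc1
F2 | step 11 | 2-[2-(benzyloxy)-5-bromophenyl]-1-(2,4,6-trihydroxyphenyl)ethan-1-one | O=C(Cc1cc(Br)ccc1OCc1ccccc1)c1c(O)cc(O)cc1O
F3 | step 11 | (2R,3S)-3-[2-(benzyloxy)-5-bromophenyl]-2-[4-(benzyloxy)phenyl]-5,7-dihydroxychroman-4-one | Brc1ccc(OCc2ccccc2)c([C@@H]2C(=O)c3c(O)cc(O)cc3O[C@H]2c2ccc(OCc3ccccc3)cc2)c1
F4 | step 7 | (1E,4S,5S)-4-[2-(benzyloxy)-5-bromophenyl]-5-[4-(benzyloxy)phenyl]-5-hydroxy-1-methoxypent-1-en-3-one | Brc1ccc(OCc2ccccc2)c([C@@H]([C@H](O)c2ccc(OCc3ccccc3)cc2)C(=O)/C=C/OC)c1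
F5 | step 7 | (2S,3S)-3-[2-(benzyloxy)-5-bromophenyl]-2-[4-(benzyloxy)phenyl]-2,3-dihydro-4H-pyran-4-one | Brc1ccc(OCc2ccccc2)c([C@@H]2C(=O)C=CO[C@@H]2c2ccc(OCc3ccccc3)cc2)c1
F6 | step 8 | (2S,3R)-3-[2-(benzyloxy)-5-bromophenyl]-2-[4-(benzyloxy)phenyl]-5-iodo-2,3-dihydro-4H-pyran-4-one | Brc1ccc(OCc2ccccc2)c([C@H]2C(=O)C(I)=CO[C@@H]2c2ccc(OCc3ccccc3)cc2)c1
F7 | step 14 | (2S,3R)-3-[2-(benzyloxy)-5-ethenylphenyl]-2-[4-(benzyloxy)phenyl]-5,7-dihydroxychroman-4-one | C=Cc1ccc(OCc2ccccc2)c([C@H]2C(=O)c3c(O)cc(O)cc3O[C@@H]2c2ccc(OCc3ccccc3)cc2)c1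
F8 | step 14 | 1-[2,4-bis(benzyloxy)phenyl]prop-2-en-1-ol (racemic) | C=CC(O)c1ccc(OCc2ccccc2)cc1OCc1ccccc1
F9 | step 14 | 1-[2,4-bis(benzyloxy)phenyl]prop-2-en-1-one | C=CC(=O)c1ccc(OCc2ccccc2)cc1OCc1ccccc1
F10 | step 15 | (2S,3R)-3-(5-bromo-2-hydroxyphenyl)-5,7-dihydroxy-2-(4-hydroxyphenyl)chroman-4-one | Brc1ccc(O)c([C@H]2C(=O)c3c(O)cc(O)cc3O[C@@H]2c2ccc(O)cc2)c1
F11 | step 15 | 2,4-bis(methoxymethoxy)benzaldehyde | O=Cc1ccc(OCOC)cc1OCOC
F12 | step 15 | (2E)-1-[2,4-bis(methoxymethoxy)phenyl]-3-(tributylstannyl)prop-2-en-1-ol (racemic) | OC(/C=C/[Sn](CCCC)(CCCC)CCCC)c1ccc(OCOC)cc1OCOC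
F13 | step 15 | (2E)-1-[2,4-bis(methoxymethoxy)phenyl]-3-(tributylstannyl)prop-2-en-1-one | O=C(/C=C/[Sn](CCCC)(CCCC)CCCC)c1ccc(OCOC)cc1OCOC
F14 | step 15 | (2S,3R)-3-{5-[(1E)-3-[2,4-bis(methoxymethoxy)phenyl]-3-oxoprop-1-en-1-yl]-2-hydroxyphenyl}-5,7-dihydroxy-2-(4-hydroxyphenyl)chroman-4-one | O=C(/C=C/c1ccc(O)c([C@H]2C(=O)c3c(O)cc(O)cc3O[C@@H]2c2ccc(O)cc2)c1)c1ccc(OCOC)cc1OCOC
A1 | alternative 1 | 4-bromo-2-[(2S,3R)-5,7-bis(benzyloxy)-2-(4-hydroxyphenyl)chroman-3-yl]phenyl acetate (2,3-trans) | CC(=O)Oc1ccc(Br)cc1[C@H]1Cc2c(OCc3ccccc3)cc(OCc3ccccc3)cc2O[C@@H]1c1ccc(O)cc1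
A2 | alternative 1 | 3,5-bis(benzyloxy)-2-(hydroxymethyl)phenol | OCc1c(O)cc(OCc2ccccc2)cc1OCc1ccccc1
A3 | alternative 1 | 4-bromo-2-[(E)-2-(4-hydroxyphenyl)ethenyl]phenyl acetate | CC(=O)Oc1ccc(Br)cc1/C=C/c1ccc(O)cc1
A4 | alternative 2 | 2-[5-bromo-2-(tert-butyldimethylsilyloxy)phenyl]-2-diazo-1-{2,4,6-tris[(4-benzyloxybenzyl)oxy]phenyl}ethan-1-one | O=C(C(=[N+]=[N-])c1cc(Br)ccc1O[Si](C)(C)C(C)(C)C)c1c(OCc2ccc(OCc3ccccc3)cc2)cc(OCc2ccc(OCc3ccccc3)cc2)cc1OCc1ccc(OCc2ccccc2)cc1
A5 | alternative 2 | (2S,3R)-2-[4-(benzyloxy)phenyl]-5,7-bis[(4-benzyloxybenzyl)oxy]-3-[5-bromo-2-(tert-butyldimethylsilyloxy)phenyl]chroman-4-one | Brc1ccc(O[Si](C)(C)C(C)(C)C)c([C@H]2C(=O)c3c(OCc4ccc(OCc5ccccc5)cc4)cc(OCc4ccc(OCc5ccccc5)cc4)cc3O[C@@H]2c2ccc(OCc3ccccc3)cc2)c1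
A6 | alternative 3 | methyl (2R,3S)-2-[2-(benzyloxy)-5-bromophenyl]-3-[4-(benzyloxy)phenyl]-3-(trimethylsilyloxy)propanoate | COC(=O)[C@H](c1cc(Br)ccc1OCc1ccccc1)[C@H](O[Si](C)(C)C)c1ccc(OCc2ccccc2)cc1
A7 | alternative 3 | 3,5-bis(benzyloxy)-2-(trimethylsilyl)phenyl trifluoromethanesulfonate | C[Si](C)(C)c1c(OCc2ccccc2)cc(OCc2ccccc2)cc1OS(=O)(=O)C(F)(F)F
A8 | alternative 3 | (2S,3R)-5,7-bis(benzyloxy)-3-[2-(benzyloxy)-5-bromophenyl]-2-[4-(benzyloxy)phenyl]chroman-4-one | Brc1ccc(OCc2ccccc2)c([C@H]2C(=O)c3c(OCc4ccccc4)cc(OCc4ccccc4)cc3O[C@@H]2c2ccc(OCc3ccccc3)cc2)c1
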